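## Structural features

The target is a bicyclic ent-labdane: a trans-fused decalin (ring A: C1–C5 and C10; ring B: C5–C10; labdane numbering throughout) whose C9 carries a two-carbon arm (C11–C12) ending at the α-carbon C13 of an α,β-unsaturated γ-lactone (C13=C14, C15H2–O, C16=O). Four stereocentres lie side by side along C4–C5–C10–C9, with the descriptors 4R,5S,9R,10S. C4 is quaternary with an equatorial methyl (C18) and an axial acetoxymethyl (C19); C10 is quaternary with an axial methyl (C20) syn to C19; H5 is anti to C20; the C9 chain is equatorial. Ring B carries the exocyclic C8=C17 methylene next to C9. The fragile groups are the butenolide (acidic γ-hydrogens, Michael acceptor), the primary acetate, and the 8(17)-alkene, which moves into the ring under acid. The real difficulty is the 1,3-pair of quaternary centres C4/C10 on a carbocycle with no ring heteroatom to steer reagents, combined with the need for one alkene regioisomer and one enantiomer. Opening the decalin along C4–C5 and C9–C10 lays rings A and B out as one chain in which a C3–C4 epoxide, the C5=C10 alkene and a C8=C9 allylsilane (silicon on C17) hold all of this information; the key step uses exactly this. The epoxide required, (2S,3R) at the oxirane, maps without conflict onto 3R,4R,5S,9R,10S in the bicycle, so the chain needs no stereochemical correction.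

## Logic of the disconnections

**Butenolide.** 35 is traced through 34 to 33 (the C13=C14 bond comes from a sulfoxide syn-elimination), and C12–C13 is then cut to give 28 and 31, the latter used as 32. The lactone is the most base-sensitive part and C12–C13 is the only bond joining it to the decalin, so it is attached last. The gain is a bicyclic primary iodide plus a four-carbon lactone without stereochemical content. The forward steps must alkylate a hindered, sulfur-stabilised enolate without touching the C19 acetate, and the elimination must go into the lactone ring and not toward C12.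

**C12 and C19 functional groups.** 28 goes back to 27 (C12–I from C12–Cl), 27 to 26 (acetate from alcohol) and 26 to 25 (alcohol from silyl ether). Iodide and acetate would not survive the earlier chemistry; they are unmasked in an order that keeps fluoride away from both the iodide and the butenolide. The forward steps must be selective halide exchange and desilylation of a neopentyl-type ether.

**C3 oxygen.** 25 goes back to 24 and 23 by re-installing the C3–O bond. The hydroxyl is the price of an epoxide trigger. It is removed by homolysis because C3 sits next to quaternary C4, where ionic displacement would fail or rearrange. The radical chain must spare the primary chloride and the 1,1-disubstituted alkene.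

**Key disconnection.** 23 goes back to 22 by cutting C4–C5 and C9–C10. Two rings and the centres C4, C5, C9, C10 are traded for one epoxide and two alkene geometries. The forward step needs invertive opening at the tertiary epoxide carbon, a chair–chair fold, and silicon-directed termination. A radical opening would flatten C4 and lose the geometric information, so the polar mode is essential.

**Epoxide.** 22 goes back to 21 (Si–O) and 21 to 20 (the two epoxide C–O bonds). An allylic alcohol lets a reagent-controlled epoxidation pick one alkene out of three and sets the only stereogenic element of the chain. The forward step needs high facial selectivity on a Z-trisubstituted allylic alcohol and must leave the allylsilane alone.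

**Z-alkene.** 20 goes back to 19 and then, across C3=C4, to 16 and 17, the latter used as 18. C4 with C18 and C19 arrives as a three-carbon phosphonate. The olefination must be Z-selective, because this geometry decides that C19 becomes axial.

**Chain ends.** 16 goes back to 15 (aldehyde from alcohol), 15 to 14 (alcohol from silyl ether) and 14 through 13 to 12 (C12–Cl from C12–OH). The C12 oxygen of 12 is turned at once into the spectator that serves the end-game. Every forward step here must be non-acidic because of the allylsilane.

**Allylsilane.** 12 is cut at C8–C17 to 10 and 11, and 10 at C7–C8 to 7 and 9, the latter made in the flask from 8. The trisubstituted alkene geometry is stored in a five-membered enol ether, where ring oxygen and ring carbon are necessarily cis. Replacing the oxygen by carbon with retention gives a single isomer and frees the C12 hydroxyl in the same operation. The forward steps must be an alkylation at the vinylic carbon and a coupling that does not scramble the geometry.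

**E-alkene.** 7 goes back to 6 (iodide from alcohol), and 6 is cut at C10–C20 and C5–C6 to 1, 2 and 3, the forward reaction passing through 4 and 5. A syn-carbometallation of a terminal alkyne puts the methyl group and the metal on the same side, so the two-carbon unit that replaces the metal ends up cis to C20 and the C5=C10 alkene is E as a single isomer. Three simple building blocks replace a trisubstituted alkene of defined geometry in one operation. The forward step must add methyl only to the internal alkyne carbon and keep the geometry during the transfer to the epoxide. An acid-mediated cyclopropylcarbinyl opening could not guarantee that.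

**Lactone reagent.** 31 is cut at C13–S to 29 and 30, a simple substitution.

## Other disconnections considered

Alternative 1: The cut is C3–C4 in ring A. In the forward step KN(SiMe3)2 would deprotonate the secondary nitrile of the iodo nitrile A1, and the planar nitrile anion would displace the C3 iodide (6-exo-tet) to give the bicyclic nitrile A2.
- In its favour: the C4 configuration of A1 is irrelevant; the slim nitrile should take the axial site with the methyl equatorial, which is the arrangement wanted; C3 never carries oxygen.
- Against it here: A1 already contains ring B with C5, C9 and the quaternary C10 in place, so the hardest stereochemical problem is only moved; the axial, neopentyl nitrile then needs three redox and acylation steps to become CH2OAc; a strong amide base next to a primary iodide invites elimination.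
- Comparison: on structure it closes one ring, one bond and one centre against two rings, two bonds and four centres. On mechanism it is the better plan, since an SN2 closure has no cationic side channels and needs no deoxygenation. On step economy it is expected to be longer overall, and the end-game from C12 would be the same in both plans.

Alternative 2: The cuts are C4–C18 and C5–C6 on a preformed ring A. Cu(OTf)2/phosphoramidite-catalysed addition of AlMe3 to the enone A3 would create quaternary C4, and trapping of the aluminium enolate with an allyl electrophile would set C5 trans to the new methyl, giving the ketone A4.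
- In its favour: the absolute configuration comes from a catalyst acting directly at C4; C4 and C5 appear at the final oxidation level in one flask; no C3 oxygen has to be removed. On these three points it is the better plan.
- Against it here: the step closes no ring; C9, C10 and all of ring B remain; aluminium enolates allylate sluggishly and usually need help from zerovalent palladium or transmetallation; the selectivity with a bulky, coordinating CH2OSi substituent on the β-carbon is untested; the allyl group supplies one carbon more than C6–C7.
- Comparison: structurally it delivers two centres and no ring; mechanistically it is reagent-controlled rather than substrate-encoded; in step count it is longer, because a second ring-forming key step must follow.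

Alternative 3: The cut is C9–C10 in ring B. BF3·OEt2 would ionise the tertiary C10 carbinol of the ring-A allylsilane A5, C9 would attack the cation, and loss of silicon would give the acetate A6.
- In its favour: both C10 epimers of A5 converge on one cation; the C19 acetate can be carried through, so the late protecting-group exchange disappears; C9 and the alkene are set by the same allylsilane logic as in the chosen plan, so on alkene regiocontrol the two are equal; no C3 oxygen is needed, which is better.
- Against it here: ring A with C4 and C5 must first be made in enantiopure form, for example as in Alternative 2; only one bond and one ring are formed; a tertiary carbinol under BF3·OEt2 can eliminate before it cyclises; the cis/trans ring-fusion ratio rests on a single chair-like approach with no second ring to enforce it.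
- Comparison: mechanistically it is the second half of the chosen cascade run alone, and so more predictable; structurally and in step economy it is weaker, since the chosen plan builds both rings and all four centres from an acyclic chain in one step.

Key step: step 12

Assumption (chemistry): C12 takes no part in the key step, so it is carried as a primary chloride in place of an ester; the carbon skeleton, the bonds formed and the stereochemistry of the key step are unchanged. tert-Butyldimethyl(pent-4-yn-1-yloxy)silane is taken as a catalogue compound, and 3-(phenylsulfanyl)oxolan-2-one is made in one step because its commercial supply is uncertain.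

## Route

Step 1
Reactants: 1 tert-butyldimethyl(pent-4-yn-1-yloxy)silane; 2 trimethylaluminium; 3 oxirane
Product: 6 (3E)-7-[(tert-butyldimethylsilyl)oxy]-4-methylhept-3-en-1-ol, via alkenyldimethylalane 4 (not isolated), via lithium alkenylalanate 5 (not isolated)
Conditions: 2 (2 equiv, hexanes), Cp2ZrCl2 (0.25 equiv), CH2Cl2, 0 °C to rt; excess 2 and solvent removed in vacuo; n-BuLi, THF–hexane, −78 to 0 °C; then 3 (commercial THF solution), 0 °C to rt; aq Rochelle salt
Reagents that add atoms: none
Why: Zirconium-catalysed carboalumination of a terminal alkyne (Negishi): the Me–Al bond adds syn with methyl on the internal carbon, forming C10–C20 and leaving C20 cis to the metal on C5. n-BuLi turns the alkenylalane 4 into the more nucleophilic alanate 5, which opens oxirane with retention at the alkenyl carbon (C5–C6), so only the E-homoallylic alcohol forms. The silyl ether is inert to AlMe3 at room temperature.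

Step 2
Reactants: 6 (3E)-7-[(tert-butyldimethylsilyl)oxy]-4-methylhept-3-en-1-ol
Product: 7 tert-butyl{[(4E)-7-iodo-4-methylhept-4-en-1-yl]oxy}dimethylsilane
Conditions: I2, PPh3, imidazole, CH2Cl2, 0 °C to rt
Reagents that add atoms: iodine, II
Why: Appel-type iodination: iodide displaces the alkoxyphosphonium group (SN2), and imidazole keeps the medium non-acidic so that the silyl ether and the alkene are untouched.

Step 3
Reactants: 8 2,3-dihydrofuran; 7 tert-butyl{[(4E)-7-iodo-4-methylhept-4-en-1-yl]oxy}dimethylsilane
Product: 10 tert-butyl{[(4E)-7-(4,5-dihydrofuran-2-yl)-4-methylhept-4-en-1-yl]oxy}dimethylsilane, via 5-lithio-2,3-dihydrofuran 9 (not isolated)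
Conditions: t-BuLi (pentane), THF, −78 to 0 °C; then 7, −30 °C to rt
Reagents that add atoms: none
Why: The vinylic hydrogen next to oxygen is the most acidic site of 8 (α-alkoxyvinyl lithiation), and the sp2 organolithium 9 displaces the primary iodide of 7 (SN2), forming C7–C8 and locking the future C8=C9 alkene in a ring. Homoallylic iodides are established electrophiles for this alkylation, and a small excess of 9 offsets some E2 loss.

Step 4
Reactants: 10 tert-butyl{[(4E)-7-(4,5-dihydrofuran-2-yl)-4-methylhept-4-en-1-yl]oxy}dimethylsilane; 11 (trimethylsilyl)methylmagnesium chloride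
Product: 12 (3Z,7E)-11-[(tert-butyldimethylsilyl)oxy]-8-methyl-4-[(trimethylsilyl)methyl]undeca-3,7-dien-1-ol
Conditions: 11 (3 equiv, Et2O), NiCl2(PPh3)2 (10 mol %), toluene, 90 °C; aq NH4Cl work-up
Reagents that add atoms: none
Why: Nickel-catalysed Grignard coupling at a vinylic C–O bond (Wenkert-type, established for 5-alkyl-2,3-dihydrofurans): zerovalent nickel inserts into C8–O and the silylmethyl group is delivered with retention, so C17 stands where the ring oxygen was, cis to C11, and C7 and C11 are trans (Z by the CIP rules). The Grignard reagent has no β-hydrogen, so reduction does not compete. The allylsilane and the free C12 hydroxyl appear in one operation, and the near-neutral work-up avoids protodesilylation.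

Step 5
Reactants: 12 (3Z,7E)-11-[(tert-butyldimethylsilyl)oxy]-8-methyl-4-[(trimethylsilyl)methyl]undeca-3,7-dien-1-ol
Product: 14 tert-butyl{[(4E,8Z)-11-chloro-4-methyl-8-[(trimethylsilyl)methyl]undeca-4,8-dien-1-yl]oxy}dimethylsilane, via primary mesylate 13 (not isolated)
Conditions: MsCl, Et3N, THF, 0 °C; then LiCl, 55 °C
Reagents that add atoms: methanesulfonyl chloride, CS(=O)(=O)Cl (atoms kept only in 13); lithium chloride, [Li+].[Cl-]
Why: Sulfonylation and SN2 displacement by chloride under non-acidic conditions; the high chloride concentration keeps direct substitution ahead of any participation by the allylsilane. A primary chloride is inert to fluoride, base, hydride, Lewis acid and silyl radicals in the steps ahead and is one halide exchange away from the iodide needed at the end.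

Step 6
Reactants: 14 tert-butyl{[(4E,8Z)-11-chloro-4-methyl-8-[(trimethylsilyl)methyl]undeca-4,8-dien-1-yl]oxy}dimethylsilane
Product: 15 (4E,8Z)-11-chloro-4-methyl-8-[(trimethylsilyl)methyl]undeca-4,8-dien-1-ol
Conditions: Bu4NF, THF, 0 °C
Reagents that add atoms: none
Why: Fluoride cleaves the primary Si–O bond; at 0 °C neither the allyl–silicon bond nor the primary chloride reacts.

Step 7
Reactants: 15 (4E,8Z)-11-chloro-4-methyl-8-[(trimethylsilyl)methyl]undeca-4,8-dien-1-ol
Product: 16 (4E,8Z)-11-chloro-4-methyl-8-[(trimethylsilyl)methyl]undeca-4,8-dienal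
Conditions: SO3·pyridine, DMSO, i-Pr2NEt, CH2Cl2, 0 °C
Reagents that add atoms: none
Why: Parikh–Doering oxidation (activated DMSO): base-mediated collapse of the alkoxysulfonium ylide gives the aldehyde without acid or metal oxidant, so the acid-sensitive allylsilane survives.

Step 8
Reactants: 16 (4E,8Z)-11-chloro-4-methyl-8-[(trimethylsilyl)methyl]undeca-4,8-dienal; 17 ethyl 2-[bis(2,2,2-trifluoroethoxy)phosphoryl]propanoate
Product: 19 ethyl (2Z,6E,10Z)-13-chloro-2,6-dimethyl-10-[(trimethylsilyl)methyl]trideca-2,6,10-trienoate, via potassium phosphonate carbanion 18 (not isolated)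
Conditions: 17, KN(SiMe3)2, 18-crown-6, THF, −78 °C; then 16
Reagents that add atoms: none
Why: Still–Gennari olefination: the electron-poor phosphonate with a dissociated potassium counter-ion lets the oxaphosphetane collapse faster than it equilibrates, giving the kinetic Z-enoate. This geometry puts C19 cis to the chain and later makes it axial.

Step 9
Reactants: 19 ethyl (2Z,6E,10Z)-13-chloro-2,6-dimethyl-10-[(trimethylsilyl)methyl]trideca-2,6,10-trienoate
Product: 20 (2Z,6E,10Z)-13-chloro-2,6-dimethyl-10-[(trimethylsilyl)methyl]trideca-2,6,10-trien-1-ol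
Conditions: i-Bu2AlH (2.2 equiv), CH2Cl2, −78 °C
Reagents that add atoms: none
Why: 1,2-Reduction of the conjugated ester to the allylic alcohol by two hydride transfers at low temperature; alkene geometry, chloride and allylsilane are untouched.

Step 10
Reactants: 20 (2Z,6E,10Z)-13-chloro-2,6-dimethyl-10-[(trimethylsilyl)methyl]trideca-2,6,10-trien-1-ol
Product: 21 [(2S,3R)-3-{(3E,7Z)-10-chloro-3-methyl-7-[(trimethylsilyl)methyl]deca-3,7-dien-1-yl}-2-methyloxiran-2-yl]methanol
Conditions: Ti(OiPr)4 (10 mol %), L-(+)-diethyl tartrate (12 mol %), t-BuOOH (decane), 4 Å sieves, CH2Cl2, −20 °C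
Reagents that add atoms: tert-butyl hydroperoxide, CC(C)(C)OO
Why: Sharpless asymmetric epoxidation: the titanium tartrate–hydroperoxide complex binds the allylic alcohol, so only C3=C4 of the three alkenes is oxidised. L-(+)-Tartrate delivers oxygen to the face that gives the (2S,3R)-epoxide, the same sense as nerol to (2S,3R)-epoxynerol. This is the only stereogenic element of the chain and fixes the absolute configuration of everything that follows.

Step 11
Reactants: 21 [(2S,3R)-3-{(3E,7Z)-10-chloro-3-methyl-7-[(trimethylsilyl)methyl]deca-3,7-dien-1-yl}-2-methyloxiran-2-yl]methanol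
Product: 22 tert-butyl{[(2S,3R)-3-{(3E,7Z)-10-chloro-3-methyl-7-[(trimethylsilyl)methyl]deca-3,7-dien-1-yl}-2-methyloxiran-2-yl]methoxy}diphenylsilane
Conditions: t-BuPh2SiCl, imidazole, CH2Cl2, 0 °C to rt
Reagents that add atoms: tert-butylchlorodiphenylsilane, CC(C)(C)[Si](Cl)(c1ccccc1)c1ccccc1
Why: Silylation of the primary alcohol under imidazole buffering; the bulky, weakly Lewis-basic silyl ether cannot attack C4 as an ester carbonyl would, and it withstands MeAlCl2.

Step 12
Reactants: 22 tert-butyl{[(2S,3R)-3-{(3E,7Z)-10-chloro-3-methyl-7-[(trimethylsilyl)methyl]deca-3,7-dien-1-yl}-2-methyloxiran-2-yl]methoxy}diphenylsilane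
Product: 23 (3R,4R,5S,9R,10S)-19-[(tert-butyldiphenylsilyl)oxy]-12-chloro-13,14,15,16-tetranorlabd-8(17)-en-3-ol
Conditions: MeAlCl2 (2.2 equiv, hexanes), CH2Cl2, −78 °C; Et3N, then aq NaHCO3
Reagents that add atoms: none
Why: MeAlCl2 binds the epoxide oxygen and polarises the bond to the tertiary carbon C4; C5 of the E-alkene attacks C4 anti to the departing oxygen (inversion at C4, C3–O kept), the developing C10 cation is taken by C9 of the allylsilane, and the β-silyl cation at C8 loses Me3Si to leave C8=C17 as the only alkene. The closest known reaction type is the Lewis-acid epoxy-polyene cyclisation with allylsilane termination. Ring A closes 6-endo with respect to both the epoxide (the C3–C4 bond ends up inside the ring) and the C5=C10 alkene, and ring B closes 6-endo-trig at the allylsilane, both through a chair–chair fold. C3 keeps the R configuration from step 10 and its oxygen becomes equatorial; C4 is set by the invertive opening, so the carbon that was cis to the chain on the Z-derived epoxide becomes the axial C19 (the descriptor changes from S to R). C5 and C10 follow from anti addition across the E-alkene (trans fusion, C20 syn to C19), and C9 follows from the C7/C11-trans geometry of C8=C9, which puts the chloroethyl arm equatorial. The step needs opening at C4 rather than C3, six- rather than five-membered rings and a single alkene regioisomer; the tertiary character of C4 and C10, the chair fold and the β-effect of silicon secure these. The absolute sense is relayed from the epoxide alone, because the fold that keeps C3–O equatorial exposes only one face of C5=C10. The silyl ether cannot participate at C4 and the primary chloride does not ionise at −78 °C.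

Step 13
Reactants: 23 (3R,4R,5S,9R,10S)-19-[(tert-butyldiphenylsilyl)oxy]-12-chloro-13,14,15,16-tetranorlabd-8(17)-en-3-ol
Product: 24 O-[(3R,4R,5S,9R,10S)-19-(tert-butyldiphenylsilyloxy)-12-chloro-13,14,15,16-tetranorlabd-8(17)-en-3-yl] 1H-imidazole-1-carbothioate
Conditions: 1,1'-thiocarbonyldiimidazole, DMAP (cat.), toluene, 90 °C
Reagents that add atoms: 1,1'-thiocarbonyldiimidazole, S=C(n1ccnc1)n1ccnc1
Why: Thioacylation of the hindered equatorial C3 alcohol by acyl transfer gives the radical precursor without strong base, CS2 or MeI.

Step 14
Reactants: 24 O-[(3R,4R,5S,9R,10S)-19-(tert-butyldiphenylsilyloxy)-12-chloro-13,14,15,16-tetranorlabd-8(17)-en-3-yl] 1H-imidazole-1-carbothioate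
Product: 25 tert-butyl{[(4R,5S,9R,10S)-12-chloro-13,14,15,16-tetranorlabd-8(17)-en-19-yl]oxy}diphenylsilane
Conditions: (Me3Si)3SiH (1.3 equiv), AIBN (cat.), toluene, 85 °C
Reagents that add atoms: none
Why: Barton–McCombie deoxygenation with a silane in place of a tin hydride: the silyl radical adds to C=S, the adduct fragments to the secondary C3 radical and hydrogen transfer gives the methylene group. Addition to the thiocarbonyl is orders of magnitude faster than chlorine abstraction from a primary chloride, and no stereocentre is touched.

Step 15
Reactants: 25 tert-butyl{[(4R,5S,9R,10S)-12-chloro-13,14,15,16-tetranorlabd-8(17)-en-19-yl]oxy}diphenylsilane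
Product: 26 (4R,5S,9R,10S)-12-chloro-13,14,15,16-tetranorlabd-8(17)-en-19-ol
Conditions: Bu4NF, THF, rt to 45 °C
Reagents that add atoms: none
Why: Fluoride cleaves the neopentyl-type silyl ether; this is done before any iodide or butenolide is present, since both would suffer under basic fluoride, whereas the primary chloride does not react with hydrated Bu4NF at this temperature.

Step 16
Reactants: 26 (4R,5S,9R,10S)-12-chloro-13,14,15,16-tetranorlabd-8(17)-en-19-ol
Product: 27 (4R,5S,9R,10S)-12-chloro-13,14,15,16-tetranorlabd-8(17)-en-19-yl acetate
Conditions: Ac2O, pyridine, DMAP (cat.), CH2Cl2, rt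
Reagents that add atoms: acetic anhydride, CC(=O)OC(C)=O
Why: DMAP-catalysed acylation of the hindered primary alcohol installs the acetate of the target.

Step 17
Reactants: 27 (4R,5S,9R,10S)-12-chloro-13,14,15,16-tetranorlabd-8(17)-en-19-yl acetate
Product: 28 (4R,5S,9R,10S)-12-iodo-13,14,15,16-tetranorlabd-8(17)-en-19-yl acetate
Conditions: NaI, butan-2-one, 80 °C
Reagents that add atoms: sodium iodide, [Na+].[I-]
Why: Finkelstein halide exchange (SN2), driven by precipitation of NaCl; the neopentyl acetate and the alkene are inert.

Step 18
Reactants: 29 3-bromooxolan-2-one (racemic); 30 sodium benzenethiolate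
Product: 31 3-(phenylsulfanyl)oxolan-2-one (racemic)
Conditions: THF, 0 °C to rt
Reagents that add atoms: none
Why: SN2 displacement of the activated α-bromide by thiolate; the non-volatile sodium salt avoids handling free thiophenol.

Step 19
Reactants: 28 (4R,5S,9R,10S)-12-iodo-13,14,15,16-tetranorlabd-8(17)-en-19-yl acetate; 31 3-(phenylsulfanyl)oxolan-2-one
Product: 33 (4R,5S,9R,10S)-19-acetoxy-13-(phenylsulfanyl)labd-8(17)-en-16,15-olide (both C13 epimers), via lithium enolate 32 (not isolated)
Conditions: 31, LiN(SiMe3)2, THF, −78 °C; then 28, DMPU, −78 °C to rt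
Reagents that add atoms: none
Why: SN2 alkylation of a sulfur-stabilised lactone enolate with a primary iodide, the established way to attach the precursor of an α-substituted butenolide; the stabilised tertiary enolate does not attack the hindered acetate, and DMPU replaces HMPA. The new C13 centre is destroyed in the next step, so both epimers are used.

Step 20
Reactants: 33 (4R,5S,9R,10S)-19-acetoxy-13-(phenylsulfanyl)labd-8(17)-en-16,15-olide
Product: 35 (4R,5S,9R,10S)-19-acetoxylabda-8(17),13-dien-16,15-olide, via sulfoxide 34 (not isolated)
Conditions: m-CPBA (1.0 equiv), CH2Cl2, −78 °C; then Et3N, toluene, 100 °C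
Reagents that add atoms: m-chloroperbenzoic acid, OOC(=O)c1cccc(Cl)c1 (oxygen kept only in 34)
Why: Chemoselective S-oxidation (the sulfide is far more nucleophilic than the 1,1-disubstituted alkene at −78 °C) followed by thermal syn-elimination of benzenesulfenic acid; for 3-alkyl-3-sulfinyl butanolides elimination into the ring gives the conjugated butenolide. Et3N buffers the carboxylic acid so that C8=C17 does not migrate.

## Compound list

1 | tert-butyldimethyl(pent-4-yn-1-yloxy)silane | C#CCCCO[Si](C)(C)C(C)(C)C | starting material
2 | trimethylaluminium | C[Al](C)C | starting material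
3 | oxirane | C1CO1 | starting material
4 | {(1E)-5-[(tert-butyldimethylsilyl)oxy]-2-methylpent-1-en-1-yl}dimethylaluminium | CC(C)(C)[Si](C)(C)OCCC/C(C)=C/[Al](C)C | intermediate (not isolated)
5 | lithium butyl{(1E)-5-[(tert-butyldimethylsilyl)oxy]-2-methylpent-1-en-1-yl}dimethylaluminate | CC(C)(C)[Si](C)(C)OCCC/C(C)=C/[Al-](C)(C)CCCC.[Li+] | intermediate (not isolated)
6 | (3E)-7-[(tert-butyldimethylsilyl)oxy]-4-methylhept-3-en-1-ol | CC(C)(C)[Si](C)(C)OCCC/C(C)=C/CCO | intermediate
7 | tert-butyl{[(4E)-7-iodo-4-methylhept-4-en-1-yl]oxy}dimethylsilane | CC(C)(C)[Si](C)(C)OCCC/C(C)=C/CCI | intermediate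
8 | 2,3-dihydrofuran | C1=COCC1 | starting material
9 | 5-lithio-2,3-dihydrofuran | [Li]C1=CCCO1 | intermediate (not isolated)
10 | tert-butyl{[(4E)-7-(4,5-dihydrofuran-2-yl)-4-methylhept-4-en-1-yl]oxy}dimethylsilane | CC(C)(C)[Si](C)(C)OCCC/C(C)=C/CCC1=CCCO1 | intermediate
11 | (trimethylsilyl)methylmagnesium chloride | C[Si](C)(C)C[Mg]Cl | starting material
12 | (3Z,7E)-11-[(tert-butyldimethylsilyl)oxy]-8-methyl-4-[(trimethylsilyl)methyl]undeca-3,7-dien-1-ol | CC(C)(C)[Si](C)(C)OCCC/C(C)=C/CC/C(C[Si](C)(C)C)=C/CCO | intermediate
13 | (3Z,7E)-11-[(tert-butyldimethylsilyl)oxy]-8-methyl-4-[(trimethylsilyl)methyl]undeca-3,7-dien-1-yl methanesulfonate | CC(C)(C)[Si](C)(C)OCCC/C(C)=C/CC/C(C[Si](C)(C)C)=C/CCOS(C)(=O)=O | intermediate (not isolated)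
14 | tert-butyl{[(4E,8Z)-11-chloro-4-methyl-8-[(trimethylsilyl)methyl]undeca-4,8-dien-1-yl]oxy}dimethylsilane | CC(C)(C)[Si](C)(C)OCCC/C(C)=C/CC/C(C[Si](C)(C)C)=C/CCCl | intermediate
15 | (4E,8Z)-11-chloro-4-methyl-8-[(trimethylsilyl)methyl]undeca-4,8-dien-1-ol | OCCC/C(C)=C/CC/C(C[Si](C)(C)C)=C/CCCl | intermediate
16 | (4E,8Z)-11-chloro-4-methyl-8-[(trimethylsilyl)methyl]undeca-4,8-dienal | O=CCC/C(C)=C/CC/C(C[Si](C)(C)C)=C/CCCl | intermediate
17 | ethyl 2-[bis(2,2,2-trifluoroethoxy)phosphoryl]propanoate | CCOC(=O)C(C)P(=O)(OCC(F)(F)F)OCC(F)(F)F | starting material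
18 | potassium salt of the carbanion of 17 | CCOC(=O)[C-](C)P(=O)(OCC(F)(F)F)OCC(F)(F)F.[K+] | intermediate (not isolated)
19 | ethyl (2Z,6E,10Z)-13-chloro-2,6-dimethyl-10-[(trimethylsilyl)methyl]trideca-2,6,10-trienoate | CCOC(=O)/C(C)=C\CC/C(C)=C/CC/C(C[Si](C)(C)C)=C/CCCl | intermediate
20 | (2Z,6E,10Z)-13-chloro-2,6-dimethyl-10-[(trimethylsilyl)methyl]trideca-2,6,10-trien-1-ol | OC/C(C)=C\CC/C(C)=C/CC/C(C[Si](C)(C)C)=C/CCCl | intermediate
21 | [(2S,3R)-3-{(3E,7Z)-10-chloro-3-methyl-7-[(trimethylsilyl)methyl]deca-3,7-dien-1-yl}-2-methyloxiran-2-yl]methanol | OC[C@]1(C)O[C@@H]1CC/C(C)=C/CC/C(C[Si](C)(C)C)=C/CCCl | intermediate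
22 | tert-butyl{[(2S,3R)-3-{(3E,7Z)-10-chloro-3-methyl-7-[(trimethylsilyl)methyl]deca-3,7-dien-1-yl}-2-methyloxiran-2-yl]methoxy}diphenylsilane | CC(C)(C)[Si](c1ccccc1)(c1ccccc1)OC[C@]1(C)O[C@@H]1CC/C(C)=C/CC/C(C[Si](C)(C)C)=C/CCCl | intermediate (key-step precursor)
23 | (3R,4R,5S,9R,10S)-19-[(tert-butyldiphenylsilyl)oxy]-12-chloro-13,14,15,16-tetranorlabd-8(17)-en-3-ol (ent series, equatorial 3-OH) | C=C1CC[C@@H]2[C@](C)(CO[Si](c3ccccc3)(c3ccccc3)C(C)(C)C)[C@H](O)CC[C@@]2(C)[C@@H]1CCCl | intermediate (key-step product)
24 | O-[(3R,4R,5S,9R,10S)-19-(tert-butyldiphenylsilyloxy)-12-chloro-13,14,15,16-tetranorlabd-8(17)-en-3-yl] 1H-imidazole-1-carbothioate | C=C1CC[C@@H]2[C@](C)(CO[Si](c3ccccc3)(c3ccccc3)C(C)(C)C)[C@H](OC(=S)n3ccnc3)CC[C@@]2(C)[C@@H]1CCCl | intermediate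
25 | tert-butyl{[(4R,5S,9R,10S)-12-chloro-13,14,15,16-tetranorlabd-8(17)-en-19-yl]oxy}diphenylsilane | C=C1CC[C@@H]2[C@](C)(CO[Si](c3ccccc3)(c3ccccc3)C(C)(C)C)CCC[C@@]2(C)[C@@H]1CCCl | intermediate
26 | (4R,5S,9R,10S)-12-chloro-13,14,15,16-tetranorlabd-8(17)-en-19-ol | C=C1CC[C@@H]2[C@](C)(CO)CCC[C@@]2(C)[C@@H]1CCCl | intermediate
27 | (4R,5S,9R,10S)-12-chloro-13,14,15,16-tetranorlabd-8(17)-en-19-yl acetate | C=C1CC[C@@H]2[C@](C)(COC(C)=O)CCC[C@@]2(C)[C@@H]1CCCl | intermediate
28 | (4R,5S,9R,10S)-12-iodo-13,14,15,16-tetranorlabd-8(17)-en-19-yl acetate | C=C1CC[C@@H]2[C@](C)(COC(C)=O)CCC[C@@]2(C)[C@@H]1CCI | intermediate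
29 | 3-bromooxolan-2-one (α-bromo-γ-butyrolactone, racemic) | BrC1CCOC1=O | starting material
30 | sodium benzenethiolate | [Na+].[S-]c1ccccc1 | starting material
31 | 3-(phenylsulfanyl)oxolan-2-one (racemic) | O=C1OCCC1Sc1ccccc1 | intermediate
32 | lithium enolate of 31 | [Li+].[O-]C1=C(Sc2ccccc2)CCO1 | intermediate (not isolated)
33 | (4R,5S,9R,10S)-19-acetoxy-13-(phenylsulfanyl)labd-8(17)-en-16,15-olide (both C13 epimers) | C=C1CC[C@@H]2[C@](C)(COC(C)=O)CCC[C@@]2(C)[C@@H]1CCC1(Sc2ccccc2)CCOC1=O | intermediate
34 | (4R,5S,9R,10S)-19-acetoxy-13-(phenylsulfinyl)labd-8(17)-en-16,15-olide (diastereomer mixture at C13 and S) | C=C1CC[C@@H]2[C@](C)(COC(C)=O)CCC[C@@]2(C)[C@@H]1CCC1(S(=O)c2ccccc2)CCOC1=O | intermediate (not isolated)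
35 | (4R,5S,9R,10S)-19-acetoxylabda-8(17),13-dien-16,15-olide (19-acetoxy-ent-labda-8(17),13-dien-16,15-olide) | C=C1CC[C@@H]2[C@](C)(COC(C)=O)CCC[C@@]2(C)[C@@H]1CCC1=CCOC1=O | target

## Step count and least certain steps

Total: 20 steps. Longest linear sequence: 19 steps (steps 1–17, 19 and 20; step 18 is a one-step branch).

**Step 12 (key step).** The most likely failure is interruption of the cascade. The CH2OSi group on C4 withdraws electron density, so ionisation of C4–O is slower than in a simple trisubstituted epoxide. Chloride delivery from aluminium, a 1,2-hydride shift to a C3 ketone, or proton loss after ring A can then compete with the second ring closure.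
Fallback: change the terminator, not the Lewis acid. It sets out from 10 and keeps the cyclic enol ether as the π-nucleophile, which should trap the C10 cation faster than an allylsilane and cannot lose a proton to the wrong position. The operations of steps 6 to 11 applied to 10 would give in turn dihydrofuranyl alcohol F1, aldehyde F2, Z-enoate F3, Z-allylic alcohol F4, epoxy alcohol F5 and epoxy silyl ether F6. MeAlCl2 cyclisation of F6 would end in a ring-fused oxocarbenium ion, hydrolysed on work-up to hydroxy ketone F7, in which C9 can equilibrate to the equatorial arm. Wittig methylenation (Ph3P=CH2) would place the alkene at C8=C17 and give diol F8. Chlorination of the primary hydroxyl alone (PPh3, N-chlorosuccinimide) comes back to the route at 23.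

**Step 4.** Insertion of zerovalent nickel into the hindered, trisubstituted vinylic C–O bond may be slow with a bulky, weakly nucleophilic silylmethyl Grignard reagent. Long heating invites loss of alkene geometry through nickel hydride isomerisation, and the product can be protodesilylated on work-up.
Fallback: build the same alkene by syn-carbometallation. It sets out from 7: LiC≡CH·H2NCH2CH2NH2 in DMSO would give terminal alkyne F9. Silylmethylcopper F10, made from 11 and CuBr·SMe2, would add across the triple bond with the silicon-bearing carbon on C8 and copper on C9 to give alkenylcopper F11. Its capture by oxirane 3 (as the cuprate) would form C9–C11 with retention and come back to the route at 12.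

**Step 10.** Incomplete facial selectivity is the risk. Allylic alcohols with a substituent cis to CH2OH are epoxidised more slowly and less selectively, and the minor enantiomer would travel through the cyclisation unnoticed.
Fallback: secure optical purity downstream by diastereomer separation. It sets out from 26, which is esterified with (S)-naproxen (carbodiimide, DMAP) to naproxen ester F12. The minor diastereomer is removed by crystallisation or chromatography, and reductive cleavage with i-Bu2AlH comes back to the route at 26.

**Step 14.** The radical chain may stall. The thiocarbamate sits on a hindered carbon next to quaternary C4, so the adduct radical can be reduced before it fragments (returning alcohol), and forcing the reaction with excess silane starts to reduce C–Cl.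
Fallback: remove the oxygen through the ketone. It sets out from 23: oxidation (Dess–Martin periodinane) would give ketone F13, condensation with tosylhydrazide would give tosylhydrazone F14, and reduction with catecholborane followed by NaOAc would come back to the route at 25.

**Step 20.** The thermal syn-elimination may run toward C12 and give the alkylidene lactone, and the peracid or the hot acidic medium may epoxidise or shift C8=C17.
Fallback: make C12–C13 on an intact butenolide. It sets out from 28: zinc insertion (Zn, LiCl, THF) would give alkylzinc iodide F15, and Negishi coupling with 3-bromofuran-2(5H)-one (Pd2(dba)3, SPhos) would come back to the route at 35, bypassing 33 and 34.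

## Further compounds

F1 | step 12 | (4E)-7-(4,5-dihydrofuran-2-yl)-4-methylhept-4-en-1-ol | OCCC/C(C)=C/CCC1=CCCO1
F2 | step 12 | (4E)-7-(4,5-dihydrofuran-2-yl)-4-methylhept-4-enal | O=CCC/C(C)=C/CCC1=CCCO1
F3 | step 12 | ethyl (2Z,6E)-9-(4,5-dihydrofuran-2-yl)-2,6-dimethylnona-2,6-dienoate | CCOC(=O)/C(C)=C\CC/C(C)=C/CCC1=CCCO1
F4 | step 12 | (2Z,6E)-9-(4,5-dihydrofuran-2-yl)-2,6-dimethylnona-2,6-dien-1-ol | OC/C(C)=C\CC/C(C)=C/CCC1=CCCO1
F5 | step 12 | {(2S,3R)-3-[(3E)-6-(4,5-dihydrofuran-2-yl)-3-methylhex-3-en-1-yl]-2-methyloxiran-2-yl}methanol | OC[C@]1(C)O[C@@H]1CC/C(C)=C/CCC1=CCCO1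
F6 | step 12 | tert-butyl({(2S,3R)-3-[(3E)-6-(4,5-dihydrofuran-2-yl)-3-methylhex-3-en-1-yl]-2-methyloxiran-2-yl}methoxy)diphenylsilane | CC(C)(C)[Si](c1ccccc1)(c1ccccc1)OC[C@]1(C)O[C@@H]1CC/C(C)=C/CCC1=CCCO1
F7 | step 12 | 19-(tert-butyldiphenylsilyloxy)-3,12-dihydroxy-13,14,15,16,17-pentanor-ent-labdan-8-one (ring centres as in 23) | O=C1CC[C@@H]2[C@](C)(CO[Si](c3ccccc3)(c3ccccc3)C(C)(C)C)[C@H](O)CC[C@@]2(C)[C@@H]1CCO
F8 | step 12 | 19-(tert-butyldiphenylsilyloxy)-13,14,15,16-tetranor-ent-labd-8(17)-ene-3,12-diol (ring centres as in 23) | C=C1CC[C@@H]2[C@](C)(CO[Si](c3ccccc3)(c3ccccc3)C(C)(C)C)[C@H](O)CC[C@@]2(C)[C@@H]1CCO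
F9 | step 4 | tert-butyl{[(4E)-4-methylnon-4-en-8-yn-1-yl]oxy}dimethylsilane | CC(C)(C)[Si](C)(C)OCCC/C(C)=C/CCC#C
F10 | step 4 | [(trimethylsilyl)methyl]copper | C[Si](C)(C)C[Cu]
F11 | step 4 | {(1Z,5E)-9-[(tert-butyldimethylsilyl)oxy]-6-methyl-2-[(trimethylsilyl)methyl]nona-1,5-dien-1-yl}copper | CC(C)(C)[Si](C)(C)OCCC/C(C)=C/CC/C(C[Si](C)(C)C)=C/[Cu]
F12 | step 10 | (4R,5S,9R,10S)-12-chloro-13,14,15,16-tetranorlabd-8(17)-en-19-yl (2S)-2-(6-methoxynaphthalen-2-yl)propanoate | C=C1CC[C@@H]2[C@](C)(COC(=O)[C@@H](C)c3ccc4cc(OC)ccc4c3)CCC[C@@]2(C)[C@@H]1CCCl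
F13 | step 14 | (4R,5S,9R,10S)-19-[(tert-butyldiphenylsilyl)oxy]-12-chloro-13,14,15,16-tetranorlabd-8(17)-en-3-one | C=C1CC[C@@H]2[C@](C)(CO[Si](c3ccccc3)(c3ccccc3)C(C)(C)C)C(=O)CC[C@@]2(C)[C@@H]1CCCl
F14 | step 14 | 4-methylbenzenesulfonylhydrazone of F13 | C=C1CC[C@@H]2[C@](C)(CO[Si](c3ccccc3)(c3ccccc3)C(C)(C)C)C(=NNS(=O)(=O)c3ccc(C)cc3)CC[C@@]2(C)[C@@H]1CCCl
F15 | step 20 | [(4R,5S,9R,10S)-19-acetoxy-13,14,15,16-tetranorlabd-8(17)-en-12-yl]zinc iodide | C=C1CC[C@@H]2[C@](C)(COC(C)=O)CCC[C@@]2(C)[C@@H]1CC[Zn]I
A1 | alternative 1 | 2-[3-{2-[(tert-butyldimethylsilyl)oxy]ethyl}-2-(3-iodopropyl)-2-methyl-4-methylidenecyclohexyl]propanenitrile (ring centres as in 35; either C4 epimer) | C=C1CC[C@H](C(C)C#N)[C@@](C)(CCCI)[C@@H]1CCO[Si](C)(C)C(C)(C)C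
A2 | alternative 1 | 12-[(tert-butyldimethylsilyl)oxy]-13,14,15,16-tetranor-ent-labd-8(17)-ene-19-nitrile (axial nitrile) | C=C1CC[C@@H]2[C@](C)(C#N)CCC[C@@]2(C)[C@@H]1CCO[Si](C)(C)C(C)(C)C
A3 | alternative 2 | 3-{[(tert-butyldiphenylsilyl)oxy]methyl}cyclohex-2-en-1-one | O=C1C=C(CO[Si](c2ccccc2)(c2ccccc2)C(C)(C)C)CCC1
A4 | alternative 2 | 2-allyl-3-methyl-3-{[(tert-butyldiphenylsilyl)oxy]methyl}cyclohexan-1-one (allyl cis to silyloxymethyl) | O=C1CCC[C@@](C)(CO[Si](c2ccccc2)(c2ccccc2)C(C)(C)C)[C@H]1CC=C
A5 | alternative 3 | {2-[(3Z)-6-[(tert-butyldiphenylsilyl)oxy]-3-[(trimethylsilyl)methyl]hex-3-en-1-yl]-3-hydroxy-1,3-dimethylcyclohexyl}methyl acetate (C4 and C5 as in 35; either C10 epimer) | CC1(O)CCC[C@@](C)(COC(C)=O)[C@H]1CC/C(C[Si](C)(C)C)=C/CCO[Si](c1ccccc1)(c1ccccc1)C(C)(C)C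
A6 | alternative 3 | (4R,5S,9R,10S)-12-[(tert-butyldiphenylsilyl)oxy]-13,14,15,16-tetranorlabd-8(17)-en-19-yl acetate | C=C1CC[C@@H]2[C@](C)(COC(C)=O)CCC[C@@]2(C)[C@@H]1CCO[Si](c1ccccc1)(c1ccccc1)C(C)(C)C
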